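- I followed one rate.

all flasks: substrate 0.20 M
- autumn: partner A 0.20 M; partner B 0.80 M; run made earlier
- dawn: partner A 0.20 M; partner B 0.54 M; run made earlier
- dusk: partner A 0.20 M; partner B 1.2 M; run made earlier
- midnight: partner A 0.30 M; partner B 0.80 M; run made earlier
- zeta: partner A 0.200 M (fed, over 20.0 min); partner B 0.800 M; all but partner A at the start; partner A goes in evenly over 20.0 min, the run ends at 25 min; time 25 min
- gamma: partner A 0.200 M; partner B 0.800 M; a closed flask charged with all of it at once and left for 25 min; time 25 min
- delta: partner A 0.200 M; partner B 0.800 M (fed, over 20.0 min); all but partner B at the start; partner B goes in evenly over 20.0 min, the run ends at 25 min; time 25 min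
- epsilon: partner A 0.200 M; partner B 0.800 M; a single well-mixed tank run continuously and read at steady state, 25 min in it on average

- autumn (time / min: open intermediate / %, target / %, substrate / %): 1.33: 6.4, 6.0, 84.9; 4.00: 8.0, 19.3, 62.3; 8.00: 11.2, 30.2, 44.3; 10.0: 14.5, 33.1, 38.2; 15.0: 22.8, 36.1, 29.2; 20.0: 29.5, 37.3, 22.4; 25.0: 35.0, 37.5, 18.0
- dawn (time / min: open intermediate / %, target / %, substrate / %): 4.00: 5.4, 14.2, 72.7; 8.00: 6.6, 23.7, 57.3; 10.0: 7.7, 27.7, 52.0; 15.0: 10.6, 33.0, 42.4; 20.0: 14.9, 35.5, 36.1; 25.0: 18.5, 37.0, 31.9
- dusk (time / min: open intermediate / %, target / %, substrate / %): 4.00: 12.0, 26.0, 49.7; 8.00: 21.8, 34.7, 31.3; 10.0: 27.7, 35.6, 25.8; 15.0: 39.3, 36.2, 16.9; 20.0: 46.9, 36.5, 11.1; 25.0: 51.5, 36.3, 8.3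
- midnight (time / min: open intermediate / %, target / %, substrate / %): 2.00: 5.5, 10.3, 77.8; 6.00: 6.9, 26.7, 53.3; 12.0: 10.7, 37.8, 36.3; 20.0: 19.2, 42.0, 26.1; 25.0: 24.6, 42.1, 21.3

(scatter of a reading: 0.3 percentage points)

- percentages count the substrate that a species holds: one idle adduct counts as two
- target is meant together with its idle adduct
- the stated concentrations are those of everything mixed, before any reaction; amounts are the same in each set-up
- steps thought possible: substrate + partner B -> open intermediate; partner B + partner A -> second intermediate; open intermediate + second intermediate -> target; 2 second intermediate -> homo product; substrate + target <-> idle adduct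
- the feed brings no volume worth counting
- the earlier runs were made in a closed, stirred flask
- in an amount of target, one idle adduct counts as one target

- the set-up with the highest amount of open intermediate at the outlet or at the end, in percent of the substrate put in ("none" if the first two lie within 2 percentage points) (zeta / gamma / delta / epsilon / none)
- amount of open intermediate at the outlet or at the end, in percent of the substrate put in, zeta
- amount of open intermediate at the outlet or at the end, in percent of the substrate put in, gamma
- amount of open intermediate at the outlet or at the end, in percent of the substrate put in, delta
- amount of open intermediate at the outlet or at the end, in percent of the substrate put in, epsilon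

- Open intermediate and target together count the substrate past the first step, so the autumn run, a closed flask, gave a starting rate of 0.0932 min⁻¹ of the charge.
- At 25.0 min that sum stood at 72.5%; this is the opened share, the part of the charge past the first step.
- Three factors then lowered the rate. The unopened part was 27.5% of the charge, and of that a fraction 0.655 was free, the rest being held in idle adduct.
- Partner B stood at 0.569 of its charge, if each opening and each partner A took one partner B. Freezing partner B makes this step pseudo-first-order in the substrate.
- Multiplied, the factors give 0.102, so I reckoned the end rate at 0.00954 min⁻¹, less than the start. The last interval read 0.0114 min⁻¹.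
- The opened share of the autumn run therefore moved slowly at the end, and the first step, as proposed, holds no partner A. I froze the share for flasks charged with all their partner B: open intermediate at the end is the opened share minus target. For gamma, which repeats autumn, that gave 35.0%.
- The forecast gave zeta 7%, gamma 35%, delta 17% and epsilon 8.5%, with gamma highest, holding that what “keeps the second intermediate dilute favours coupling”.
- The flasks gave zeta 4.04%, gamma 35.8%, delta 19.3% and epsilon 6.45%, so gamma stood highest.

    substrate + partner B → open intermediate (k = 0.130 M⁻¹ min⁻¹)
    partner B + partner A → second intermediate (k = 0.600 M⁻¹ min⁻¹)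
    open intermediate + second intermediate → target (k = 45.0 M⁻¹ min⁻¹)
    2 second intermediate → homo product (k = 39.0 M⁻¹ min⁻¹)
    substrate + target ⇌ idle adduct, settled at all times (K = 8.70 M⁻¹)

- The loss of second intermediate to homo product was the largest single effect on the gap between zeta and gamma: zeta stood 32 percentage points below gamma, and without that loss the two ended 0.041 points apart. In zeta, the frozen share minus its target of 71.7% left 0.800%, against 4.04% in the flask. In the neighbour of zeta charged with 0.080 M of partner A, the frozen share minus its target of 38.1% left 34.4%, and that flask held 44.5%.

The numbers in the tables stem from a simulated flask for an exercise; noise was put on by code.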